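The numbers in the tables were generated by integration on assumed constants, and the scatter is random.

The first thing we ask of a flask is what is left of its substrate when we read it. Nobody read that here: the readings show target, so we reckon it by counting lifetimes.

| flask | substrate | partner | temperature | remark | time |
|---|---|---|---|---|---|
| summer | 20 mM | 0.87 equiv | 15 °C | run made earlier |  |
| autumn | 20 mM | 2 equiv | 35 °C | run made earlier |  |
| noon | 10 mM | 1.3 equiv | 15 °C | run made earlier |  |
| Thursday's | 20 mM | 1.30 equiv |  | at 20 °C until 4.0 min, from then on at 50 °C | 8.0 min |
| Saturday's | 20 mM | 1.30 equiv | 20 °C |  | 8.0 min |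
| Wednesday's | 20 mM | 1.30 equiv | 35 °C |  | 8.0 min |
| Sunday's | 20 mM | 1.30 equiv | 50 °C |  | 8.0 min |

- summer (time / min: target / %): 0.417: 0; 1.33: 3; 2.50: 5; 3.00: 0; 5.00: 1; 6.00: 3; 8.00: 5
- autumn (time / min: target / %): 0.333: 0; 0.500: 0; 0.667: 3; 1.33: 5; 2.50: 17; 4.00: 20
- noon (time / min: target / %): 0.667: 0; 1.33: 0; 2.50: 2; 4.00: 1; 8.00: 4

(scatter of a reading: 2 percentage points)

- a reading or a percentage of target counts all its forms, free or not

- the best flask by amount of target, in percent of the substrate charged; "all alike" if 1.5 percentage points covers them all (Thursday's / Saturday's / Wednesday's / Sunday's / all alike)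
- amount of target at the end, in percent of the substrate charged, Thursday's
- amount of target at the end, in percent of the substrate charged, Saturday's
- amount of target at the end, in percent of the substrate charged, Wednesday's
- amount of target at the end, in percent of the substrate charged, Sunday's

We take the lifetime τ of the substrate as the time the first slope of target would need to reach the run's last reading. After n lifetimes, c(substrate) has fallen to e^(−n) of its charge. We assume that target is a fixed share S (the selectivity) of the substrate used.

Noon and summer read 4 % and 5 % at 8.00 min, with 1.3 equiv and 0.87 equiv of partner and with 10 mM and 20 mM of substrate. That gap lies within the scatter of 2 percentage points, so we put neither charge into τ.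

The autumn run gives τ = 2.94 min at 35 °C. Its slope against the summer slope gives a factor 10.9. Those two runs differ in partner as well as in temperature, and the summer reading is poor, but we read the whole factor as temperature. Scaled to a step from 35 °C to 50 °C, that is 5.99. So τ is 0.491 min at 50 °C and 17.6 min at 20 °C.

Sunday's time over τ is 16.3, the lifetime count. Wednesday's holds 2.72, Saturday's 0.454 and Thursday's 8.37.

Does τ matter? With τ doubled, our count still puts Sunday's substrate at 0.0289 %. Saturday's reckoned used part, though, ranges from 20.3 % to 59.7 % with τ doubled or halved. So our figure for Sunday's hangs on S, which we read from the last autumn reading, with its scatter and at 2 equiv of partner: S = 26.9 %.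

We reckon 9.82 % for Saturday's, 25.1 % for Wednesday's, and 26.9 % for Thursday's, level with 26.9 % for Sunday's.

The forecast says 10 %, 24 %, 32 % and 46 % in that order, best flask Sunday's, and of the autumn bend that “it could signal a plateau or loss at high temperature”; on Sunday's it stands higher than we do.

The flasks give 6.86 %, 27.9 %, 29.6 % and 34.1 % in that order, best flask Sunday's.

    substrate → open intermediate (k = 0.0540 min⁻¹, Ea = 87.0 kJ mol⁻¹)
    partner → decomposition product (k = 4.00 × 10⁻⁴ min⁻¹, Ea = 99.0 kJ mol⁻¹)
    2 open intermediate → homo product (k = 6.90 M⁻¹ min⁻¹, Ea = 57.0 kJ mol⁻¹)
    partner + target ⇌ idle adduct, settled at all times (K = 180 M⁻¹, ΔH = −42.0 kJ mol⁻¹)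
    partner → second intermediate (k = 0.240 min⁻¹, Ea = 81.0 kJ mol⁻¹)
    substrate + second intermediate → side product (k = 2.30 M⁻¹ min⁻¹, Ea = 52.0 kJ mol⁻¹)
    open intermediate + second intermediate → target (k = 4.20 M⁻¹ min⁻¹, Ea = 41.0 kJ mol⁻¹)
    (constants at 20 °C)

Sunday's count of 16.3 holds up: its substrate stands at 0 % at 8.00 min, and its 34.1 % of target is a share and no longer a rate, since at 80.0 min Sunday's gives 35.3 %. That share is low mainly through two open intermediate combining to homo product: Sunday's without that step gives 71.1 %.

For a repeat of Sunday's at 75 °C, the same scaling gives a count of 322, so there we expect a share and no rate. That flask ends with 0 % of its substrate and gives 28.4 % of target, with 64.3 % of homo product.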